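**Plan**
Retrosynthesis: cut the side chain at C12–C13 (syn-hydroalkylation of a 4-silyloxybutynoate) and the C8=C17 methylene; then cut ring A at C1–C2 and C4–C5 (plus one C4 methyl and the C3 oxygen).
Forward: ring B comes from p-benzoquinone monoketal; ring A is closed onto it in one operation by olefination at C1 and aldol condensation at C5 with a 2-oxobutylphosphonate; the side chain is built last.
Enabling feature: the quaternary C10 is flanked by C1 and C5, which can be held as a non-enolisable aldehyde/ketone pair on ring B, so a C2–C3–C4 ketone unit can condense at both ends to give ring A as a cyclohexadienone.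
Stereochemistry: C9 by catalytic asymmetric conjugate vinylation; C10 by enolate hydroxymethylation anti to the C9 vinyl; C5 (trans fusion) by dissolving-metal reduction; the 13Z alkene by syn-carbocupration of the ynoate.

Key step: step 6

Remark: the SMILES is read as the ent-labdane (5R,9R,10R) with a 13Z double bond; labdane numbering (C1–C20) is used for atoms in the explanations.

**Step 1**
Reactants: 1 4,4-dimethoxycyclohexa-2,5-dien-1-one; 2 2-ethenyl-4,4,5,5-tetramethyl-1,3,2-dioxaborolane
Product: 3 (5R)-5-ethenyl-4,4-dimethoxycyclohex-2-en-1-one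
Conditions: [RhCl(C2H4)2]2 (1.5 mol %), chiral bicyclo[2.2.2]octa-2,5-diene ligand (3.3 mol %, enantiomer chosen to give the 5R ketone), KOH (0.3 equiv), 1,4-dioxane/H2O 10:1, 30 °C
Reagents that add atoms: none
Why: Rhodium-catalysed asymmetric 1,4-addition of an alkenylboron reagent (Hayashi–Miyaura reaction) to the achiral dienone should set C9 under control of the chiral diene ligand, the adjacent ketal slowing a second addition.

**Step 2**
Reactants: 3
Product: 4 (5S,6S)-5-ethenyl-4,4-dimethoxy-6-methylcyclohex-2-en-1-one (methyl trans to vinyl)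
Conditions: LDA, THF, −78 °C; MeI, −78 → −40 °C
Reagents that add atoms: iodomethane CI
Why: Enolate alkylation at C10, the only enolisable position of the enone (α′), should proceed mainly trans to the vinyl group; both C10 epimers converge in step 3.

**Step 3**
Reactants: 4
Product: 5 (5S,6R)-5-ethenyl-6-(hydroxymethyl)-4,4-dimethoxy-6-methylcyclohex-2-en-1-one
Conditions: LDA, THF, −78 → −40 °C; CH2O (gas), −78 °C; AcOH quench
Reagents that add atoms: formaldehyde C=O
Why: Aldol addition of the tetrasubstituted lithium enolate to formaldehyde makes C10 quaternary, the electrophile approaching anti to the vinyl group on C9 so that C1 ends trans and the methyl cis to it.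

**Step 4**
Reactants: 5
Product: 6 (2R,3S)-3-ethenyl-2-(hydroxymethyl)-4,4-dimethoxy-2-methylcyclohexan-1-one
Conditions: [(Ph3P)CuH]6 (0.25 equiv), benzene, H2O (5 equiv), rt
Reagents that add atoms: none
Why: Conjugate reduction of the enone by the phosphine-stabilised copper hydride should saturate C6–C7 while leaving the isolated vinyl group and the free alcohol untouched.

**Step 5**
Reactants: 6
Product: 7 (1R,6S)-6-ethenyl-5,5-dimethoxy-1-methyl-2-oxocyclohexane-1-carbaldehyde
Conditions: Dess–Martin periodinane, CH2Cl2, 0 °C → rt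
Reagents that add atoms: none
Why: Dess–Martin oxidation of the neopentyl primary alcohol gives the β-keto aldehyde under non-basic conditions, and the quaternary C10 cannot epimerise.

**Step 6**
Reactants: 7; 8 diethyl (2-oxobutyl)phosphonate
Product: 10 (4aS,5S)-5-ethenyl-6,6-dimethoxy-1,4a-dimethyl-5,6,7,8-tetrahydronaphthalen-2(4aH)-one, via (E)-enone 9 (not isolated)
Conditions: LiCl, DBU, MeCN, 0 °C → rt; then NaOMe, MeOH, 60 °C
Reagents that add atoms: none
Why: The phosphonate carbanion olefinates the aldehyde carbon C1 (Horner–Wadsworth–Emmons reaction, C1=C2), and under methoxide the α′-methylene of the new enone (C4) adds to the C5 ketone and dehydrates (intramolecular aldol condensation, C4=C5), so ring A closes as a cross-conjugated cyclohexadienone in a formal [3+3] annulation of the C1–C10–C5 dicarbonyl unit with the C2–C3–C4 ketone. The closest known reaction types are the olefination of α,α-disubstituted β-keto aldehydes and the aldol closure of a Robinson annulation. Ring A closes in the 6-(enolendo)-exo-trig mode; the first-formed (E)-enone must isomerise before closure, which reversible conjugate addition of methoxide should allow, and the dienone is the thermodynamic sink. No new stereocentre arises: C10 is quaternary, C9 is not enolisable here, and C5 becomes trigonal and is set in step 8. Regiochemistry is secured by the phosphonate (only its phosphorus-bearing carbon can become C2, leaving the ethyl CH2 as C4) and by the aldehyde being far more electrophilic than the hindered ketone, while the non-nucleophilic LiCl/DBU first stage avoids deformylation of the β-keto aldehyde.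

**Step 7**
Reactants: 10
Product: 11 (4aS,5S)-5-ethenyl-6,6-dimethoxy-1,4a-dimethyl-4,4a,5,6,7,8-hexahydronaphthalen-2(3H)-one
Conditions: [(Ph3P)CuH]6 (0.25 equiv), benzene, H2O, rt
Reagents that add atoms: none
Why: Copper hydride conjugate reduction should take the disubstituted C1=C2 bond of the cross-conjugated dienone and leave the tetrasubstituted C4=C5 enone and the vinyl group.

**Step 8**
Reactants: 11
Product: 12 (4aR,5S,8aS)-5-ethenyl-6,6-dimethoxy-1,1,4a-trimethyloctahydronaphthalen-2(1H)-one
Conditions: Li, NH3 (l), THF, t-BuOH (1 equiv), −78 °C; then MeI, −78 → −33 °C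
Reagents that add atoms: iodomethane CI
Why: Dissolving-metal reductive alkylation of the enone should protonate the C5 carbanion axially (H anti to the C10 methyl, trans ring fusion) and methylate the regiodefined C3–C4 enolate at C4 to complete the gem-dimethyl group.

**Step 9**
Reactants: 12
Product: 13 (1S,4aR,8aR)-1-ethenyl-2,2-dimethoxy-5,5,8a-trimethyldecahydronaphthalene
Conditions: N2H4·H2O, KOH, diethylene glycol, 130 → 200 °C, N2
Reagents that add atoms: none
Why: Wolff–Kishner reduction (Huang-Minlon conditions) removes the C3 carbonyl next to the gem-dimethyl carbon, and the ketal and the terminal alkene should tolerate the basic medium.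

**Step 10**
Reactants: 14 tert-butyldimethyl(prop-2-yn-1-yloxy)silane
Product: 16 2-(trimethylsilyl)ethyl 4-[(tert-butyldimethylsilyl)oxy]but-2-ynoate, via lithium acetylide 15 (not isolated)
Conditions: n-BuLi, THF, −78 °C; then 2-(trimethylsilyl)ethyl 4-nitrophenyl carbonate, −78 → 0 °C; AcOH quench
Reagents that add atoms: 2-(trimethylsilyl)ethyl 4-nitrophenyl carbonate C[Si](C)(C)CCOC(=O)Oc1ccc(cc1)[N+](=O)[O-]
Why: Acylation of the lithium acetylide by the activated carbonate, with 4-nitrophenoxide as leaving group, gives the ynoate with a fluoride-cleavable ester.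

**Step 11**
Reactants: 13; 16
Product: 18 2-(trimethylsilyl)ethyl (2Z)-3-{[(tert-butyldimethylsilyl)oxy]methyl}-5-[(1S,4aR,8aR)-2,2-dimethoxy-5,5,8a-trimethyldecahydronaphthalen-1-yl]pent-2-enoate, via alkylborane 17 (not isolated)
Conditions: 9-BBN dimer, THF, 60 °C; then 16, CuOAc (5 mol %), P(OPh)3 (10 mol %), t-BuOK (10 mol %), t-BuOH (1 equiv), 1,4-dioxane, 40 °C
Reagents that add atoms: none
Why: Anti-Markovnikov hydroboration of the only alkene followed by copper-catalysed conjugate addition of the B-alkyl group to the alkynoate (syn-carbocupration, then protonation) should put C12 and H cis, giving the 13Z geometry with CH2O cis to the ester.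

**Step 12**
Reactants: 18
Product: 19 2-(trimethylsilyl)ethyl (2Z)-3-{[(tert-butyldimethylsilyl)oxy]methyl}-5-[(1S,4aR,8aR)-5,5,8a-trimethyl-2-oxodecahydronaphthalen-1-yl]pent-2-enoate
Conditions: PPTS (cat.), acetone/H2O 10:1, rt
Reagents that add atoms: water O
Why: Mild acid hydrolysis of the dimethyl ketal frees the C8 ketone while the silyl ether and both esters should survive, and C9 keeps its equatorial (thermodynamic) side chain.

**Step 13**
Reactants: 19
Product: 20 2-(trimethylsilyl)ethyl (2Z)-3-{[(2-methylpropanoyl)oxy]methyl}-5-[(1S,4aR,8aR)-5,5,8a-trimethyl-2-oxodecahydronaphthalen-1-yl]pent-2-enoate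
Conditions: (i-PrCO)2O (3 equiv), Cu(OTf)2 (5 mol %), CH2Cl2, 0 °C → rt
Reagents that add atoms: isobutyric anhydride CC(C)C(=O)OC(=O)C(C)C
Why: Lewis acid-catalysed direct conversion of the silyl ether into the ester avoids a free (Z)-γ-hydroxy enoate that would lactonise, and it is run before the acid-sensitive exocyclic alkene exists.

**Step 14**
Reactants: 20
Product: 21 2-(trimethylsilyl)ethyl (2Z)-3-{[(2-methylpropanoyl)oxy]methyl}-5-[(1R,4aR,8aR)-5,5,8a-trimethyl-2-methylidenedecahydronaphthalen-1-yl]pent-2-enoate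
Conditions: Zn, CH2Br2, TiCl4, THF/CH2Cl2, 0 °C → rt
Reagents that add atoms: dibromomethane BrCBr
Why: Takai–Lombardo methylenation is non-basic and ketone-selective, so the hindered, enolisable C8 ketone should be converted in the presence of the enoate and the isobutyrate.

**Step 15**
Reactants: 21
Product: 22 (2Z)-3-{[(2-methylpropanoyl)oxy]methyl}-5-[(1R,4aR,8aR)-5,5,8a-trimethyl-2-methylidenedecahydronaphthalen-1-yl]pent-2-enoic acid (target)
Conditions: TBAF (1.5 equiv), THF, 0 °C; then dilute HCl to pH 4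
Reagents that add atoms: none
Why: Fluoride-induced β-elimination of the 2-(trimethylsilyl)ethyl ester releases the carboxylate, and the isobutyrate and both alkenes should be untouched.

**Compound list**
1 | 4,4-dimethoxycyclohexa-2,5-dien-1-one | COC1(OC)C=CC(=O)C=C1 | starting material
2 | 2-ethenyl-4,4,5,5-tetramethyl-1,3,2-dioxaborolane | C=CB1OC(C)(C)C(C)(C)O1 | starting material
3 | (5R)-5-ethenyl-4,4-dimethoxycyclohex-2-en-1-one | COC1(OC)C=CC(=O)C[C@@H]1C=C | intermediate
4 | (5S,6S)-5-ethenyl-4,4-dimethoxy-6-methylcyclohex-2-en-1-one | COC1(OC)C=CC(=O)[C@@H](C)[C@@H]1C=C | intermediate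
5 | (5S,6R)-5-ethenyl-6-(hydroxymethyl)-4,4-dimethoxy-6-methylcyclohex-2-en-1-one | COC1(OC)C=CC(=O)[C@@](C)(CO)[C@@H]1C=C | intermediate
6 | (2R,3S)-3-ethenyl-2-(hydroxymethyl)-4,4-dimethoxy-2-methylcyclohexan-1-one | COC1(OC)CCC(=O)[C@@](C)(CO)[C@@H]1C=C | intermediate
7 | (1R,6S)-6-ethenyl-5,5-dimethoxy-1-methyl-2-oxocyclohexane-1-carbaldehyde | COC1(OC)CCC(=O)[C@@](C)(C=O)[C@@H]1C=C | intermediate
8 | diethyl (2-oxobutyl)phosphonate | CCC(=O)CP(=O)(OCC)OCC | starting material
9 | (2S,3S)-3-ethenyl-4,4-dimethoxy-2-methyl-2-[(1E)-3-oxopent-1-en-1-yl]cyclohexan-1-one | COC1(OC)CCC(=O)[C@@](C)(/C=C/C(=O)CC)[C@@H]1C=C | intermediate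
10 | (4aS,5S)-5-ethenyl-6,6-dimethoxy-1,4a-dimethyl-5,6,7,8-tetrahydronaphthalen-2(4aH)-one | COC1(OC)CCC2=C(C)C(=O)C=C[C@@]2(C)[C@@H]1C=C | intermediate
11 | (4aS,5S)-5-ethenyl-6,6-dimethoxy-1,4a-dimethyl-4,4a,5,6,7,8-hexahydronaphthalen-2(3H)-one | COC1(OC)CCC2=C(C)C(=O)CC[C@@]2(C)[C@@H]1C=C | intermediate
12 | (4aR,5S,8aS)-5-ethenyl-6,6-dimethoxy-1,1,4a-trimethyloctahydronaphthalen-2(1H)-one | COC1(OC)CC[C@@H]2C(C)(C)C(=O)CC[C@@]2(C)[C@@H]1C=C | intermediate
13 | (1S,4aR,8aR)-1-ethenyl-2,2-dimethoxy-5,5,8a-trimethyldecahydronaphthalene | COC1(OC)CC[C@@H]2C(C)(C)CCC[C@@]2(C)[C@@H]1C=C | intermediate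
14 | tert-butyldimethyl(prop-2-yn-1-yloxy)silane | C#CCO[Si](C)(C)C(C)(C)C | starting material
15 | lithium 3-[(tert-butyldimethylsilyl)oxy]prop-1-yn-1-ide | [Li]C#CCO[Si](C)(C)C(C)(C)C | intermediate
16 | 2-(trimethylsilyl)ethyl 4-[(tert-butyldimethylsilyl)oxy]but-2-ynoate | C[Si](C)(C)CCOC(=O)C#CCO[Si](C)(C)C(C)(C)C | intermediate
17 | 9-{2-[(1S,4aR,8aR)-2,2-dimethoxy-5,5,8a-trimethyldecahydronaphthalen-1-yl]ethyl}-9-borabicyclo[3.3.1]nonane | COC1(OC)CC[C@@H]2C(C)(C)CCC[C@@]2(C)[C@@H]1CCB1C2CCCC1CCC2 | intermediate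
18 | 2-(trimethylsilyl)ethyl (2Z)-3-{[(tert-butyldimethylsilyl)oxy]methyl}-5-[(1S,4aR,8aR)-2,2-dimethoxy-5,5,8a-trimethyldecahydronaphthalen-1-yl]pent-2-enoate | COC1(OC)CC[C@@H]2C(C)(C)CCC[C@@]2(C)[C@@H]1CC/C(=C/C(=O)OCC[Si](C)(C)C)CO[Si](C)(C)C(C)(C)C | intermediate
19 | 2-(trimethylsilyl)ethyl (2Z)-3-{[(tert-butyldimethylsilyl)oxy]methyl}-5-[(1S,4aR,8aR)-5,5,8a-trimethyl-2-oxodecahydronaphthalen-1-yl]pent-2-enoate | O=C1CC[C@@H]2C(C)(C)CCC[C@@]2(C)[C@@H]1CC/C(=C/C(=O)OCC[Si](C)(C)C)CO[Si](C)(C)C(C)(C)C | intermediate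
20 | 2-(trimethylsilyl)ethyl (2Z)-3-{[(2-methylpropanoyl)oxy]methyl}-5-[(1S,4aR,8aR)-5,5,8a-trimethyl-2-oxodecahydronaphthalen-1-yl]pent-2-enoate | O=C1CC[C@@H]2C(C)(C)CCC[C@@]2(C)[C@@H]1CC/C(=C/C(=O)OCC[Si](C)(C)C)COC(=O)C(C)C | intermediate
21 | 2-(trimethylsilyl)ethyl (2Z)-3-{[(2-methylpropanoyl)oxy]methyl}-5-[(1R,4aR,8aR)-5,5,8a-trimethyl-2-methylidenedecahydronaphthalen-1-yl]pent-2-enoate | C=C1CC[C@@H]2C(C)(C)CCC[C@@]2(C)[C@@H]1CC/C(=C/C(=O)OCC[Si](C)(C)C)COC(=O)C(C)C | intermediate
22 | (2Z)-3-{[(2-methylpropanoyl)oxy]methyl}-5-[(1R,4aR,8aR)-5,5,8a-trimethyl-2-methylidenedecahydronaphthalen-1-yl]pent-2-enoic acid | C=C1CC[C@@H]2C(C)(C)CCC[C@@]2(C)[C@@H]1CC/C(=C/C(=O)O)COC(=O)C(C)C | target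

Total step count: 15. Longest linear sequence: 14 (steps 1–9 and 11–15; step 10 prepares the ynoate).

**Steps most likely to fail**

Step 1. The rhodium-catalysed alkenyl transfer to the β-carbon next to the ketal may be slow or show poor facial selectivity. Fallback, from 1 back to 3: copper-mediated conjugate addition of vinylmagnesium bromide (CuBr·SMe2, TMSCl, THF, −78 °C, mild acidic work-up) would give racemic 5-ethenyl-4,4-dimethoxycyclohex-2-en-1-one F1. A ketoreductase-catalysed kinetic resolution (NADPH recycled with glucose and glucose dehydrogenase) would then reduce the (5S)-ketone to (5S)-5-ethenyl-4,4-dimethoxycyclohex-2-en-1-ol F2, which is separated. The unreacted (5R)-ketone is 3.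

Step 6. The β-keto aldehyde may lose its formyl group (retro-Claisen) under base, or the (E)-enone may fail to isomerise and so not close. Fallback, from 7 back to 10: a chromium-mediated Reformatsky-type addition of 1-bromobutan-2-one (CrCl2, THF, rt) to the aldehyde would give (2R,3S)-3-ethenyl-2-(1-hydroxy-3-oxopentyl)-4,4-dimethoxy-2-methylcyclohexan-1-one F3, which has no alkene geometry to correct. KOH in MeOH at 60 °C would then close C4 onto C5 by aldol condensation and eliminate the C1 hydroxyl to give 10.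

Step 11. Transfer of the alkyl group from boron to copper may be incomplete, or the alkenylcopper intermediate may lose its syn geometry before protonation. Fallback, from 13 back to 18: hydroboration–oxidation (9-BBN; NaOH, H2O2) would give 2-[(1S,4aR,8aR)-2,2-dimethoxy-5,5,8a-trimethyldecahydronaphthalen-1-yl]ethan-1-ol F4, and iodination (I2, PPh3, imidazole) would give (1S,4aR,8aR)-1-(2-iodoethyl)-2,2-dimethoxy-5,5,8a-trimethyldecahydronaphthalene F5. Iodine–lithium exchange (t-BuLi, Et2O, −78 °C), transmetalation with CuBr·SMe2 and addition of the alkylcopper to ynoate 16 (THF, −78 °C, cold protonation) is the classical stoichiometric syn-carbocupration and would give 18.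

**Further compounds**
F1 | step 1 | 5-ethenyl-4,4-dimethoxycyclohex-2-en-1-one (racemic) | COC1(OC)C=CC(=O)CC1C=C
F2 | step 1 | (5S)-5-ethenyl-4,4-dimethoxycyclohex-2-en-1-ol | COC1(OC)C=CC(O)C[C@H]1C=C
F3 | step 6 | (2R,3S)-3-ethenyl-2-(1-hydroxy-3-oxopentyl)-4,4-dimethoxy-2-methylcyclohexan-1-one | COC1(OC)CCC(=O)[C@@](C)(C(O)CC(=O)CC)[C@@H]1C=C
F4 | step 11 | 2-[(1S,4aR,8aR)-2,2-dimethoxy-5,5,8a-trimethyldecahydronaphthalen-1-yl]ethan-1-ol | COC1(OC)CC[C@@H]2C(C)(C)CCC[C@@]2(C)[C@@H]1CCO
F5 | step 11 | (1S,4aR,8aR)-1-(2-iodoethyl)-2,2-dimethoxy-5,5,8a-trimethyldecahydronaphthalene | COC1(OC)CC[C@@H]2C(C)(C)CCC[C@@]2(C)[C@@H]1CCI
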